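## Structural features

The target is a 2,3-trans dihydroflavonol 3-O-methyl ether. Benzo ring A (5-OH, 6-OMe, 7-OMe, 8-H) is fused through C4a and C8a to pyranone ring C (O1, C2, C3, C4=O). Ring C carries the 2,5-dihydroxy-4-methoxyphenyl ring B at C2 and a methoxy group at C3. The only stereocentres, C2 (R) and C3 (R), are adjacent and hold the aryl and methoxy groups trans-diequatorial. C3–H is alpha to the C4 ketone, so it can epimerise, or ring C can open by beta-elimination of O1 to an alpha-methoxychalcone. The C2–O1 bond is a benzylic aryl ether with an ortho 2'-hydroxyl and a para 4'-methoxy group, so it ionises under acid and reopens through an ortho-quinone methide under base; with O5–H free, reclosure on the wrong oxygen would turn the 5,6,7 pattern into 5,7,8. Ring B is an air-sensitive hydroquinone, and the real difficulty is to fix the absolute configuration of two labile neighbouring centres and to end with exactly one free hydroxyl (O5) on ring A. The key step exploits the fact that C2 is a benzylic carbon ortho to O2' of hydroquinone ring B: a ring B para-quinone with a CH2 at C2 and an open O1–H is an isomer of the O5-methylated flavanone, so the quinone can serve as internal oxidant for the O1–C2 bond.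

## Logic of the disconnections

**18 ⇒ 17.** Only the O5–H bond changes: O5 is capped as a methyl ether. The cap is needed because ring C must be closed while a single ring A oxygen is free. With it, ring A derives from a symmetric trioxygenated phenol. The forward step must remove one methyl group out of five; the peri relation of O5 to the C4 carbonyl singles it out, and the reagent must not ionise C2–O1.

**17 ⇒ 15 (through 16).** The O1–C2 bond is cut and two hydrogens are moved from ring B to the chain, which turns the hydroquinone into a quinone. This removes ring C and the C2 stereocentre without a change in overall oxidation level and leaves an open chain whose only stereocentre is C3. The forward step must form methide 16 and close the ring faster than C3 loses its proton, and it must deliver C2 trans to C3.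

**15 ⇒ 14 ⇒ 13.** No skeletal bond is cut; the quinone is stored as hydroquinone 14 and the three phenols as the benzyl ethers of 13. The gain is stability: neither a quinone nor a free hydroquinone has to survive organometallic steps. The demand is an oxidant that touches only the hydroquinone of 14 and a hydrogenolysis that spares the aryl ketone of 13.

**13 ⇒ 12 + 8.** The C4–C4a (acyl–aryl) bond is cut. This halves the molecule, keeps the stereocentre on the acyl partner 8 and makes ring A an aryl nucleophile 12. The forward step must stop at the ketone and must not deprotonate C3, hence the N-methoxy-N-methylamide.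

**12 ⇒ 11 ⇒ 10 ⇒ 9.** The C–Li, O–benzyl and C–Br bonds are cut in turn. The two free ring positions of 9 are equivalent, so the halogenation that decides where C4 is attached has no regiochemical choice; it only has to stop after one bromine.

**8 ⇒ 7 ⇒ 6.** The amide C–N bond and the O–CH3 bond at C3 are cut, which leads to an alpha-hydroxy ester. The methylation must work on a secondary alcohol next to an ester without a base that could epimerise C3.

**6 ⇒ 5 + 4.** The C2–C1' (CH2–aryl) bond is cut. The C2–C3–C4 unit with its C3 oxygen is then the intact, enantiopure three-carbon epoxy ester 4, so no stereocentre has to be created. The aryl nucleophile 5 must attack the terminal epoxide carbon and not the ester.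

**5 ⇒ 3 ⇒ 2 ⇒ 1.** The C–Mg, C–Br and two O–benzyl bonds are cut. The bromination of 2 must take the position para to the methoxy group, which is the electronically preferred one.

## Other disconnections considered

**Alternative 1:** Ring A is removed last by cutting C8–C8a and C4a–C5. This leaves the C8a-stannylated ring C glycal A2 and 4-chloro-2,3-dimethoxycyclobut-2-en-1-one A3.
- **Forward key step:** Pd(PPh3)4 (zerovalent palladium) would join A2 and A3 in a Stille coupling. On warming, the 4-alkenylcyclobutenone would open to a dienylketene, close at C4a–C5 by 6π electrocyclisation and tautomerise to phenol A1.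
- **In its favour:** The ring A oxygen pattern, including the free 5-hydroxyl, is written into A3. No demethylation and no regiochemical lock are needed; on this point it is better than the chosen plan. Both stereocentres exist before the key step, so C2 does not depend on an equilibration; on that point it is at least equal. The benzannulation is a known reaction type, whereas the chosen key step is not.
- **Against it here:** A2 needs three contiguous stereocentres on a 2-aryl dihydropyran, one of which (C4) is later destroyed by oxidation. Its C8a metalation competes with the acidic benzylic C2–H. After A1, desilylation at O4, oxidation of C4–OH next to a free electron-rich phenol, and removal of the two ring B silyl groups are still required, against one step in the chosen plan. Stoichiometric organotin is used.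
- **Comparison:** Structurally cleaner at ring A and mechanistically better precedented, but step economy is clearly worse (estimated well above 18 steps).

**Alternative 2:** The C3–C4 bond is cut as an alkene, which leads back to diene A5 (ring A styrene plus a branched 1-arylallyl aryl ether).
- **Forward key step:** The second-generation Grubbs catalyst RuCl2(=CHPh)(H2IMes)(PCy3) would close ring C with loss of ethylene to the 2-aryl-2H-chromene A4. A4 keeps the geometry of the target at C2; its descriptor is S only because C3 now ranks below the aryl carbon.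
- **In its favour:** Ring-closing metathesis to 2H-chromenes is robust and well precedented; here the alternative is better than the chosen plan. The C2 aryl group should steer later oxygenation of the alkene to the opposite face, which suits the trans target.
- **Against it here:** C2 in A5 and A4 is an aryl ether carbon that is both allylic and benzylic to a very electron-rich ring. It can ionise, and A4 can open electrocyclically to an ortho-quinone methide, so its configuration is insecure. Making A5 as one enantiomer is itself hard. After A4 the whole oxidation pattern of ring C is missing: C3–O and C4=O must be installed regio- and stereoselectively, C3–OH methylated, the benzyl groups removed and O5 demethylated, at least five steps after the key step.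
- **Comparison:** Equal on the ring A lock and the final demethylation. The chosen plan has C3 from the chiral pool and ring C at the correct oxidation level before closure, and is shorter.

**Alternative 3:** The C4–C4a bond is cut, which leads back to the aryloxy acid A7.
- **Forward key step:** The mixed anhydride of A7 with trifluoroacetic anhydride would acylate the ortho carbon of the trimethoxyphenoxy ring (intramolecular Friedel–Crafts acylation) to give A6.
- **In its favour:** It is a known reaction type on an electron-rich ring. The symmetric aryloxy ring gives a single regioisomer, which is equal to the chosen plan. Both stereocentres are set before closure and no quinone is handled; in precedent it is better than the chosen plan.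
- **Against it here:** The benzylic aryl ether of A7 sits next to a 4-methoxy-2-benzyloxyphenyl ring and may ionise under the acidic acylation medium, with epimerisation or elimination. The alpha-methoxy acyl trifluoroacetate may epimerise through a ketene. The stereospecific construction of that ether (substitution at an electron-rich benzylic carbon) moves the main difficulty to an earlier step. A6 still needs hydrogenolysis and the O5 demethylation, two steps against one.
- **Comparison:** This is the closest competitor. The estimated step count is similar (about 12 to 13). It is better in precedent, but weaker in the acid lability of its key intermediate and in having no means to correct C2 before debenzylation.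

Key step: step 11

Remark on the chemistry: the quinone precursor and the cyclised product were checked against the target and need no correction (C3 is R throughout, C2 is R and trans to C3). The precursor design with O5 methylated is kept. Its C3 centre is taken from commercial methyl (2R)-oxirane-2-carboxylate instead of an auxiliary alkylation, which removes two steps and the unstable trialkoxybenzyl bromide from the main line.

## Route

Step 1
Reactants: 1 2-methoxybenzene-1,4-diol (2-methoxyhydroquinone)
Product: 2 1,4-bis(benzyloxy)-2-methoxybenzene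
Conditions: BnBr (2.3 equiv), K2CO3 (3 equiv), degassed DMF, 50 °C, N2
Reagents that add atoms: benzyl bromide, BrCc1ccccc1
Why: Williamson ether synthesis on both phenols; exclusion of air keeps the hydroquinone from oxidising under base, and benzyl is chosen so that all three benzyl ethers of the route fall in one hydrogenolysis.

Step 2
Reactants: 2 1,4-bis(benzyloxy)-2-methoxybenzene
Product: 3 1,4-bis(benzyloxy)-2-bromo-5-methoxybenzene
Conditions: NBS (1.05 equiv), MeCN, 0 °C to 23 °C, dark
Reagents that add atoms: N-bromosuccinimide, O=C1CCC(=O)N1Br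
Why: Electrophilic aromatic bromination; the position para to the methoxy group and ortho to a benzyloxy group is the most activated and least hindered site of a 1,2,4-trialkoxybenzene, so one bromide should form.

Step 3
Reactants: 3 1,4-bis(benzyloxy)-2-bromo-5-methoxybenzene; 4 methyl (2R)-oxirane-2-carboxylate
Product: 6 methyl (2R)-3-[2,5-bis(benzyloxy)-4-methoxyphenyl]-2-hydroxypropanoate, via arylmagnesium bromide 5 (not isolated)
Conditions: Mg, LiCl, THF, 25 °C; then CuI (10 mol %), 4 (0.75 equiv), THF, −40 °C to −20 °C; then 1 M HCl, 0 °C
Reagents that add atoms: none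
Why: Grignard formation, then copper-catalysed opening of the epoxide at its unsubstituted carbon (organocuprate epoxide opening), which at low temperature should outrun attack on the ester; the C–O bond at the stereocentre is not broken, so the R configuration of 4 is carried over unchanged.

Step 4
Reactants: 6 methyl (2R)-3-[2,5-bis(benzyloxy)-4-methoxyphenyl]-2-hydroxypropanoate
Product: 7 methyl (2R)-3-[2,5-bis(benzyloxy)-4-methoxyphenyl]-2-methoxypropanoate
Conditions: MeI (10 equiv), Ag2O (3 equiv), 4 Å MS, MeCN, 40 °C, dark
Reagents that add atoms: iodomethane, CI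
Why: Purdie methylation; Ag2O activates MeI and acts only as a weak, non-enolising base, so the alpha stereocentre of the hydroxy ester should be retained.

Step 5
Reactants: 7 methyl (2R)-3-[2,5-bis(benzyloxy)-4-methoxyphenyl]-2-methoxypropanoate
Product: 8 (2R)-3-[2,5-bis(benzyloxy)-4-methoxyphenyl]-N,2-dimethoxy-N-methylpropanamide
Conditions: MeNHOMe·HCl (1.5 equiv), i-PrMgCl (3.0 equiv), THF, −20 °C to −10 °C; then 1 M HCl, 0 °C
Reagents that add atoms: N,O-dimethylhydroxylamine hydrochloride, CNOC.Cl
Why: Weinreb amide formation by aminolysis of the ester with the chloromagnesium amide made in the flask; at −20 °C this reagent should act as a nucleophile and not as a base, so C3 keeps its configuration.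

Step 6
Reactants: 9 3,4,5-trimethoxyphenol
Product: 10 2-bromo-3,4,5-trimethoxyphenol
Conditions: NBS (1.0 equiv), CH2Cl2, −78 °C to 0 °C
Reagents that add atoms: N-bromosuccinimide, O=C1CCC(=O)N1Br
Why: Electrophilic bromination ortho to the phenol; the two open positions are equivalent, so only one monobromide can form, and one equivalent at low temperature should hold back the dibromide.

Step 7
Reactants: 10 2-bromo-3,4,5-trimethoxyphenol
Product: 11 1-(benzyloxy)-2-bromo-3,4,5-trimethoxybenzene
Conditions: BnBr (1.2 equiv), K2CO3 (2 equiv), DMF, 23 °C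
Reagents that add atoms: benzyl bromide, BrCc1ccccc1
Why: Williamson ether synthesis; the benzyl ether masks the acidic phenol for the organolithium step and later leaves together with the ring B benzyl groups.

Step 8
Reactants: 11 1-(benzyloxy)-2-bromo-3,4,5-trimethoxybenzene; 8 (2R)-3-[2,5-bis(benzyloxy)-4-methoxyphenyl]-N,2-dimethoxy-N-methylpropanamide
Product: 13 (2R)-1-[2-(benzyloxy)-4,5,6-trimethoxyphenyl]-3-[2,5-bis(benzyloxy)-4-methoxyphenyl]-2-methoxypropan-1-one, via aryllithium 12 (not isolated)
Conditions: 11 (1.3 equiv), n-BuLi (1.3 equiv), THF, −78 °C; then 8, −78 °C to −40 °C; then 1 M HCl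
Reagents that add atoms: none
Why: Bromine–lithium exchange followed by Weinreb ketone synthesis; the metal-chelated adduct collapses only on work-up, so a second addition is excluded, and the low temperature should keep the hindered aryllithium from deprotonating C3.

Step 9
Reactants: 13 (2R)-1-[2-(benzyloxy)-4,5,6-trimethoxyphenyl]-3-[2,5-bis(benzyloxy)-4-methoxyphenyl]-2-methoxypropan-1-one
Product: 14 (2R)-3-(2,5-dihydroxy-4-methoxyphenyl)-1-(2-hydroxy-4,5,6-trimethoxyphenyl)-2-methoxypropan-1-one
Conditions: H2 (1 atm), 10% palladium on carbon (Pd/C), EtOAc, 23 °C; filtered under Ar and used at once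
Reagents that add atoms: none
Why: Catalytic hydrogenolysis of three aryl benzyl ethers; the hindered, electron-rich aryl ketone and the alkyl methyl ether should be inert under these neutral conditions, and C3 is not touched.

Step 10
Reactants: 14 (2R)-3-(2,5-dihydroxy-4-methoxyphenyl)-1-(2-hydroxy-4,5,6-trimethoxyphenyl)-2-methoxypropan-1-one
Product: 15 2-[(2R)-3-(2-hydroxy-4,5,6-trimethoxyphenyl)-2-methoxy-3-oxopropyl]-5-methoxy-1,4-benzoquinone
Conditions: Ag2O (2 equiv), Na2SO4, Et2O/CH2Cl2, 23 °C, dark, short contact; filtered through Celite
Reagents that add atoms: none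
Why: Two-electron oxidation of a para-hydroquinone to the para-quinone with Ag2O; the monohydric, hydrogen-bonded ring A phenol should not be attacked by this mild oxidant, and dry neutral conditions with a short contact time should prevent premature tautomerisation.

Step 11
Reactants: 15 2-[(2R)-3-(2-hydroxy-4,5,6-trimethoxyphenyl)-2-methoxy-3-oxopropyl]-5-methoxy-1,4-benzoquinone
Product: 17 (2R,3R)-2-(2,5-dihydroxy-4-methoxyphenyl)-3,5,6,7-tetramethoxy-2,3-dihydro-4H-chromen-4-one, via ortho-quinone methide 16 (not isolated)
Conditions: i-Pr2NEt (0.2 equiv), degassed CH2Cl2 (0.005 M), 23 °C, dark, Ar; then wash with aq. Na2S2O4 and pH 5 buffer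
Reagents that add atoms: none
Why: Proposed new method: the base removes one proton of the CH2 group on the quinone ring and the extended enolate is reprotonated on oxygen, which gives ortho-quinone methide 16 with C2 as the methide carbon. The ring A hydroxyl then adds to that carbon (oxa-conjugate addition), forming O1–C2 and rearomatising ring B as the hydroquinone, so the quinone is the internal oxidant and the step is redox-neutral. The closest known reaction type is the base- or heat-induced tautomerisation of 2-alkyl-1,4-benzoquinones to ortho-quinone methides that are captured by oxygen nucleophiles; capture by a phenol to close a flavanone ring is the untested part. Ring C closes in the 6-exo-trig mode, the attacked C2=C1' double bond lying outside the new ring. C2 is controlled by the existing C3 centre under thermodynamic control: the benzylic aryl ether can reopen to 16 through the 2'-phenoxide, so the mixture should settle on the trans isomer with aryl and methoxy both equatorial, which is 2R. The selectivity needed is ring closure ahead of proton loss at C3 (enolisation, or isomerisation of 16 to the alpha-methoxychalcone); a catalytic hindered amine, room temperature and the intramolecular six-membered capture should secure it. Only one ring A hydroxyl is free because O5 is methylated, so a single chromanone regioisomer can form. High dilution, exclusion of air and the reductive wash should limit hydrogen exchange between quinone 15 and hydroquinone 17 and return any ring B quinone of the product to 17.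

Step 12
Reactants: 17 (2R,3R)-2-(2,5-dihydroxy-4-methoxyphenyl)-3,5,6,7-tetramethoxy-2,3-dihydro-4H-chromen-4-one
Product: 18 (2R,3R)-2-(2,5-dihydroxy-4-methoxyphenyl)-5-hydroxy-3,6,7-trimethoxy-2,3-dihydro-4H-chromen-4-one
Conditions: BCl3 (1 M in CH2Cl2, 4 equiv), CH2Cl2, −78 °C to 0 °C; then ice-cold pH 7 buffer
Reagents that add atoms: none
Why: Chelation-controlled aryl methyl ether cleavage: BCl3 bridges the C4 carbonyl and the peri O5 in a six-membered chelate and chloride removes that methyl group, while the 6-, 7- and 4'-methoxy groups lack this activation and the aliphatic 3-methoxy group reacts more slowly; the ring B phenols are carried as borates, O5 stays boron-bound until hydrolysis so it cannot reclose on C2, and neither stereocentre is involved.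

## Compound list

1 | 2-methoxybenzene-1,4-diol (2-methoxyhydroquinone) | COc1cc(O)ccc1O | starting material
2 | 1,4-bis(benzyloxy)-2-methoxybenzene | COc1cc(OCc2ccccc2)ccc1OCc1ccccc1 | intermediate
3 | 1,4-bis(benzyloxy)-2-bromo-5-methoxybenzene | COc1cc(OCc2ccccc2)c(Br)cc1OCc1ccccc1 | intermediate
4 | methyl (2R)-oxirane-2-carboxylate | COC(=O)[C@H]1CO1 | starting material
5 | [2,5-bis(benzyloxy)-4-methoxyphenyl]magnesium bromide | COc1cc(OCc2ccccc2)c([Mg]Br)cc1OCc1ccccc1 | intermediate (not isolated)
6 | methyl (2R)-3-[2,5-bis(benzyloxy)-4-methoxyphenyl]-2-hydroxypropanoate | COC(=O)[C@H](O)Cc1cc(OCc2ccccc2)c(OC)cc1OCc1ccccc1 | intermediate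
7 | methyl (2R)-3-[2,5-bis(benzyloxy)-4-methoxyphenyl]-2-methoxypropanoate | COC(=O)[C@H](OC)Cc1cc(OCc2ccccc2)c(OC)cc1OCc1ccccc1 | intermediate
8 | (2R)-3-[2,5-bis(benzyloxy)-4-methoxyphenyl]-N,2-dimethoxy-N-methylpropanamide | CON(C)C(=O)[C@H](OC)Cc1cc(OCc2ccccc2)c(OC)cc1OCc1ccccc1 | intermediate
9 | 3,4,5-trimethoxyphenol | COc1cc(O)cc(OC)c1OC | starting material
10 | 2-bromo-3,4,5-trimethoxyphenol | COc1cc(O)c(Br)c(OC)c1OC | intermediate
11 | 1-(benzyloxy)-2-bromo-3,4,5-trimethoxybenzene | COc1cc(OCc2ccccc2)c(Br)c(OC)c1OC | intermediate
12 | [2-(benzyloxy)-4,5,6-trimethoxyphenyl]lithium | COc1cc(OCc2ccccc2)c([Li])c(OC)c1OC | intermediate (not isolated)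
13 | (2R)-1-[2-(benzyloxy)-4,5,6-trimethoxyphenyl]-3-[2,5-bis(benzyloxy)-4-methoxyphenyl]-2-methoxypropan-1-one | COc1cc(OCc2ccccc2)c(C(=O)[C@H](OC)Cc2cc(OCc3ccccc3)c(OC)cc2OCc2ccccc2)c(OC)c1OC | intermediate
14 | (2R)-3-(2,5-dihydroxy-4-methoxyphenyl)-1-(2-hydroxy-4,5,6-trimethoxyphenyl)-2-methoxypropan-1-one | COc1cc(O)c(C(=O)[C@H](OC)Cc2cc(O)c(OC)cc2O)c(OC)c1OC | intermediate
15 | 2-[(2R)-3-(2-hydroxy-4,5,6-trimethoxyphenyl)-2-methoxy-3-oxopropyl]-5-methoxy-1,4-benzoquinone | COc1cc(O)c(C(=O)[C@@H](CC2=CC(=O)C(OC)=CC2=O)OC)c(OC)c1OC | intermediate (key-step precursor)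
16 | 4-hydroxy-6-[(2R)-3-(2-hydroxy-4,5,6-trimethoxyphenyl)-2-methoxy-3-oxopropylidene]-3-methoxycyclohexa-2,4-dien-1-one (ortho-quinone methide, alkene geometry not defined) | COc1cc(O)c(C(=O)[C@@H](C=C2C=C(O)C(OC)=CC2=O)OC)c(OC)c1OC | intermediate (not isolated)
17 | (2R,3R)-2-(2,5-dihydroxy-4-methoxyphenyl)-3,5,6,7-tetramethoxy-2,3-dihydro-4H-chromen-4-one (5-O-methyl ether of the target) | COc1cc(O)c([C@H]2Oc3cc(OC)c(OC)c(OC)c3C(=O)[C@@H]2OC)cc1O | intermediate (key-step product)
18 | (2R,3R)-2-(2,5-dihydroxy-4-methoxyphenyl)-5-hydroxy-3,6,7-trimethoxy-2,3-dihydro-4H-chromen-4-one | COc1cc(O)c([C@H]2Oc3cc(OC)c(OC)c(O)c3C(=O)[C@@H]2OC)cc1O | target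

## Step count and least certain steps

Total step count: 12. Longest linear sequence: 10 steps (steps 1 to 5 and 8 to 12, from 1).

**Step 11 (key step, new method).**
- **What may go wrong:** Proton loss at C3 of 16 may compete with ring closure, giving isomerisation to the alpha-methoxychalcone and loss of the C3 configuration. Hydrogen exchange between unreacted 15 and product 17 may put the product into its ring B quinone form, which can over-oxidise towards the flavone. The amine may add to the methoxyquinone.
- **Fallback (known chemistry):** A benzylic C–H oxidation replaces the internal redox; it sets out from 10 and returns at 17. Phenol 10 is protected with MOMCl and i-Pr2NEt as 2-bromo-3,4,5-trimethoxy-1-(methoxymethoxy)benzene F1. Bromine–lithium exchange (n-BuLi, THF, −78 °C) gives [4,5,6-trimethoxy-2-(methoxymethoxy)phenyl]lithium F2, which is acylated by 8 to (2R)-3-[2,5-bis(benzyloxy)-4-methoxyphenyl]-2-methoxy-1-[4,5,6-trimethoxy-2-(methoxymethoxy)phenyl]propan-1-one F3. HCl in MeOH removes the acetal to give (2R)-3-[2,5-bis(benzyloxy)-4-methoxyphenyl]-1-(2-hydroxy-4,5,6-trimethoxyphenyl)-2-methoxypropan-1-one F4. DDQ (CH2Cl2, 0 °C) should abstract hydride from the ring B benzylic CH2, which is para to the 4'-methoxy group, and the ring A phenol should capture the cation (oxidative cyclisation of a 2'-hydroxydihydrochalcone). This gives (2R,3R)-2-[2,5-bis(benzyloxy)-4-methoxyphenyl]-3,5,6,7-tetramethoxy-2,3-dihydro-4H-chromen-4-one F5, the same compound as A6. Hydrogenolysis (H2, Pd/C, EtOAc) returns to 17, where any cis isomer can still be equilibrated with a trace of base.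

**Step 12.**
- **What may go wrong:** The Lewis acid may ionise the C2–O1 bond, helped by the free 2'-hydroxyl and the 4'-methoxy group, with ring opening or epimerisation. The neighbouring 6-methoxy group may also be cleaved.
- **Fallback:** Ring B is deactivated before the demethylation; it sets out from 17 and returns at 18. Ac2O and pyridine give (2R,3R)-2-(2,5-diacetoxy-4-methoxyphenyl)-3,5,6,7-tetramethoxy-2,3-dihydro-4H-chromen-4-one F6. BCl3 (CH2Cl2, −78 °C to 0 °C) then gives (2R,3R)-2-(2,5-diacetoxy-4-methoxyphenyl)-5-hydroxy-3,6,7-trimethoxy-2,3-dihydro-4H-chromen-4-one F7. Acidic methanolysis (HCl in MeOH, 0 °C to 23 °C) removes the acetates without base and gives 18.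

**Step 3.**
- **What may go wrong:** The Grignard reagent may form sluggishly from the electron-rich bromide with homocoupling, and it may add to the ester carbonyl of 4 in competition with the copper-catalysed epoxide opening.
- **Fallback:** An auxiliary-controlled alkylation replaces the epoxide opening; it sets out from 2 and returns at 8.
  - Vilsmeier–Haack formylation (POCl3, DMF; aq. NaOAc) gives 2,5-bis(benzyloxy)-4-methoxybenzaldehyde F8.
  - NaBH4 gives [2,5-bis(benzyloxy)-4-methoxyphenyl]methanol F9.
  - PBr3 gives 1,4-bis(benzyloxy)-2-(bromomethyl)-5-methoxybenzene F10, used at once.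
  - (4S)-4-benzyl-3-(methoxyacetyl)-1,3-oxazolidin-2-one F11, from methoxyacetyl chloride and the lithiated oxazolidinone, is deprotonated with NaN(SiMe3)2 (THF, −78 °C) to the sodium (Z)-enolate of the imide F12.
  - Evans alkylation of F12 with F10 on the face away from the benzyl group gives (4S)-4-benzyl-3-{(2R)-3-[2,5-bis(benzyloxy)-4-methoxyphenyl]-2-methoxypropanoyl}-1,3-oxazolidin-2-one F13.
  - Me2AlN(OMe)Me, from AlMe3 and MeNHOMe·HCl, converts F13 into 8.

**Step 8.**
- **What may go wrong:** The hindered, basic aryllithium may deprotonate the alpha-methoxy amide, which would erode the C3 configuration and stall the conversion.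
- **Fallback:** Addition to an aldehyde, then oxidation; it sets out from 8 and returns at 13. LiAlH4 (THF, −78 °C) reduces 8 to (2R)-3-[2,5-bis(benzyloxy)-4-methoxyphenyl]-2-methoxypropanal F14. Aryllithium 12 adds at −78 °C to give (2R)-1-[2-(benzyloxy)-4,5,6-trimethoxyphenyl]-3-[2,5-bis(benzyloxy)-4-methoxyphenyl]-2-methoxypropan-1-ol F15 as both carbinol epimers. Dess–Martin oxidation gives 13.

## Further compounds

F1 | step 11 | 2-bromo-3,4,5-trimethoxy-1-(methoxymethoxy)benzene | COCOc1cc(OC)c(OC)c(OC)c1Br
F2 | step 11 | [4,5,6-trimethoxy-2-(methoxymethoxy)phenyl]lithium | COCOc1cc(OC)c(OC)c(OC)c1[Li]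
F3 | step 11 | (2R)-3-[2,5-bis(benzyloxy)-4-methoxyphenyl]-2-methoxy-1-[4,5,6-trimethoxy-2-(methoxymethoxy)phenyl]propan-1-one | COCOc1cc(OC)c(OC)c(OC)c1C(=O)[C@H](OC)Cc1cc(OCc2ccccc2)c(OC)cc1OCc1ccccc1
F4 | step 11 | (2R)-3-[2,5-bis(benzyloxy)-4-methoxyphenyl]-1-(2-hydroxy-4,5,6-trimethoxyphenyl)-2-methoxypropan-1-one | COc1cc(O)c(C(=O)[C@H](OC)Cc2cc(OCc3ccccc3)c(OC)cc2OCc2ccccc2)c(OC)c1OC
F5 | step 11 | (2R,3R)-2-[2,5-bis(benzyloxy)-4-methoxyphenyl]-3,5,6,7-tetramethoxy-2,3-dihydro-4H-chromen-4-one | COc1cc(OCc2ccccc2)c([C@H]2Oc3cc(OC)c(OC)c(OC)c3C(=O)[C@@H]2OC)cc1OCc1ccccc1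
F6 | step 12 | (2R,3R)-2-(2,5-diacetoxy-4-methoxyphenyl)-3,5,6,7-tetramethoxy-2,3-dihydro-4H-chromen-4-one | COc1cc(OC(C)=O)c([C@H]2Oc3cc(OC)c(OC)c(OC)c3C(=O)[C@@H]2OC)cc1OC(C)=O
F7 | step 12 | (2R,3R)-2-(2,5-diacetoxy-4-methoxyphenyl)-5-hydroxy-3,6,7-trimethoxy-2,3-dihydro-4H-chromen-4-one | COc1cc(OC(C)=O)c([C@H]2Oc3cc(OC)c(OC)c(O)c3C(=O)[C@@H]2OC)cc1OC(C)=O
F8 | step 3 | 2,5-bis(benzyloxy)-4-methoxybenzaldehyde | COc1cc(OCc2ccccc2)c(C=O)cc1OCc1ccccc1
F9 | step 3 | [2,5-bis(benzyloxy)-4-methoxyphenyl]methanol | COc1cc(OCc2ccccc2)c(CO)cc1OCc1ccccc1
F10 | step 3 | 1,4-bis(benzyloxy)-2-(bromomethyl)-5-methoxybenzene | COc1cc(OCc2ccccc2)c(CBr)cc1OCc1ccccc1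
F11 | step 3 | (4S)-4-benzyl-3-(methoxyacetyl)-1,3-oxazolidin-2-one | COCC(=O)N1[C@@H](Cc2ccccc2)COC1=O
F12 | step 3 | sodium (Z)-enolate of (4S)-4-benzyl-3-(methoxyacetyl)-1,3-oxazolidin-2-one | CO/C=C(\O[Na])N1[C@@H](Cc2ccccc2)COC1=O
F13 | step 3 | (4S)-4-benzyl-3-{(2R)-3-[2,5-bis(benzyloxy)-4-methoxyphenyl]-2-methoxypropanoyl}-1,3-oxazolidin-2-one | COc1cc(OCc2ccccc2)c(C[C@@H](OC)C(=O)N2[C@@H](Cc3ccccc3)COC2=O)cc1OCc1ccccc1
F14 | step 8 | (2R)-3-[2,5-bis(benzyloxy)-4-methoxyphenyl]-2-methoxypropanal | O=C[C@H](OC)Cc1cc(OCc2ccccc2)c(OC)cc1OCc1ccccc1
F15 | step 8 | (2R)-1-[2-(benzyloxy)-4,5,6-trimethoxyphenyl]-3-[2,5-bis(benzyloxy)-4-methoxyphenyl]-2-methoxypropan-1-ol (both C1 epimers) | COc1cc(OCc2ccccc2)c(C(O)[C@H](OC)Cc2cc(OCc3ccccc3)c(OC)cc2OCc2ccccc2)c(OC)c1OC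
A1 | alternative 1 | (2R,3R,4R)-4-(tert-butyldimethylsilyloxy)-3,6,7-trimethoxy-2-[4-methoxy-2,5-bis(triisopropylsilyloxy)phenyl]chroman-5-ol | COc1cc(O[Si](C(C)C)(C(C)C)C(C)C)c([C@H]2Oc3cc(OC)c(OC)c(O)c3[C@@H](O[Si](C)(C)C(C)(C)C)[C@@H]2OC)cc1O[Si](C(C)C)(C(C)C)C(C)C
A2 | alternative 1 | tributyl{(2R,3R,4R)-4-(tert-butyldimethylsilyloxy)-3-methoxy-2-[4-methoxy-2,5-bis(triisopropylsilyloxy)phenyl]-3,4-dihydro-2H-pyran-6-yl}stannane | COc1cc(O[Si](C(C)C)(C(C)C)C(C)C)c([C@H]2OC([Sn](CCCC)(CCCC)CCCC)=C[C@@H](O[Si](C)(C)C(C)(C)C)[C@@H]2OC)cc1O[Si](C(C)C)(C(C)C)C(C)C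
A3 | alternative 1 | 4-chloro-2,3-dimethoxycyclobut-2-en-1-one | COC1=C(OC)C(Cl)C1=O
A4 | alternative 2 | (2S)-2-[2,5-bis(benzyloxy)-4-methoxyphenyl]-5,6,7-trimethoxy-2H-chromene | COc1cc(OCc2ccccc2)c([C@H]2Oc3cc(OC)c(OC)c(OC)c3C=C2)cc1OCc1ccccc1
A5 | alternative 2 | 1,4-bis(benzyloxy)-2-methoxy-5-[1-(2-ethenyl-3,4,5-trimethoxyphenoxy)prop-2-en-1-yl]benzene, single enantiomer with the geometry of A4 | COc1cc(OCc2ccccc2)c([C@H](C=C)Oc2cc(OC)c(OC)c(OC)c2C=C)cc1OCc1ccccc1
A6 | alternative 3 | (2R,3R)-2-[2,5-bis(benzyloxy)-4-methoxyphenyl]-3,5,6,7-tetramethoxy-2,3-dihydro-4H-chromen-4-one | COc1cc(OCc2ccccc2)c([C@H]2Oc3cc(OC)c(OC)c(OC)c3C(=O)[C@@H]2OC)cc1OCc1ccccc1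
A7 | alternative 3 | (2R,3R)-3-[2,5-bis(benzyloxy)-4-methoxyphenyl]-2-methoxy-3-(3,4,5-trimethoxyphenoxy)propanoic acid | COc1cc(OCc2ccccc2)c([C@@H](Oc2cc(OC)c(OC)c(OC)c2)[C@@H](OC)C(=O)O)cc1OCc1ccccc1
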